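**Plan**
Locants: ring C1 (C=O), C2 (allyl), C3 (H), C4 (quaternary, OMe), C5 (OMe), C6 (H); chain C8 (CHMe), C7 (CH2Ar). Enabling feature: without the C2 allyl group and the C5 oxygen, the arms C3=C2 and C5=C6 on C4 are identical, so C4 is only prochiral. The C5 oxygen can close a five-membered ring O–C7–C8–C4–C5, and C7 is a para-oxygenated benzylic carbon where C–O can later be exchanged for C–H.
Cuts, in retrosynthetic order: ArO–Si; C5=C6 (back to CH–CH2); O5–CH3; C7–H (back to a C7–O5 bridge); C2–allyl; O–C5 (oxa-Michael); C4–OMe (phenol dearomatisation); C7–aryl (Grignard); C8–CH3 (enolate methylation).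
Forward: the C8–C7 chain is built on the para-oxygenated phenyl ring and that ring is dearomatised to the symmetric dienone. The tetrahydrofuran (the only ring made) is closed and C2 of the surviving enone is allylated. The furan ring is then opened reductively at C7, O5 is methylated and C5=C6 is restored.
Stereochemistry: C8 comes from an Evans methylation and the temporary C7 carbinol from Felkin–Anh addition. C4 and the temporary C5 come from the ring closure, steered by C7 and C8. C7 and C5 stop being stereocentres at steps 12 and 14.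
The bridge is cleaved at the saturated-ketone level. O5 then remains a discrete alcohol that is methylated without regiochemical ambiguity, and no nucleophilic C6 enol faces the C7 cation.

Key step: step 9

Remark: the locants C1–C8 defined above are used for all intermediates, whatever the systematic name says. Compounds 1, 2, 9 and 17 are taken as catalogue chemicals.

**Step 1**
Reactants: 1 4-(benzyloxy)phenylacetic acid; 2 (S)-4-benzyl-1,3-oxazolidin-2-one
Product: 4 (S)-4-benzyl-3-{[4-(benzyloxy)phenyl]acetyl}-1,3-oxazolidin-2-one, via mixed pivalic anhydride 3 (not isolated)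
Conditions: PivCl, Et3N, THF, −20 °C; then LiCl, 2, −20 °C → rt
Reagents that add atoms: pivaloyl chloride, CC(C)(C)C(=O)Cl (acyl group present in 3 only)
Why: N-acylation of an Evans auxiliary through the mixed pivalic anhydride (LiCl/Et3N variant) is routine for arylacetic acids, the hindered pivaloyl carbonyl directs attack to the arylacetyl carbonyl, and no stereocentre is touched.

**Step 2**
Reactants: 4 (S)-4-benzyl-3-{[4-(benzyloxy)phenyl]acetyl}-1,3-oxazolidin-2-one
Product: 6 (4S)-4-benzyl-3-{(2S)-2-[4-(benzyloxy)phenyl]propanoyl}-1,3-oxazolidin-2-one, via sodium Z-enolate 5 (not isolated)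
Conditions: NaHMDS (1.1 equiv), THF, −78 °C; MeI (5 equiv), −78 → −40 °C
Reagents that add atoms: iodomethane, CI; sodium hexamethyldisilazide, C[Si](C)(C)[N-][Si](C)(C)C.[Na+] (sodium present in 5 only)
Why: In this Evans asymmetric alkylation the chelated Z-enolate is methylated on the face away from the auxiliary benzyl group, which sets C8 (2S here, the same spatial arrangement as 8R in the target, where only the CIP ranking differs).

**Step 3**
Reactants: 6 (4S)-4-benzyl-3-{(2S)-2-[4-(benzyloxy)phenyl]propanoyl}-1,3-oxazolidin-2-one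
Product: 7 (2S)-2-[4-(benzyloxy)phenyl]propan-1-ol
Conditions: LiBH4, H2O (1.1 equiv), Et2O, 0 °C
Reagents that add atoms: none
Why: Reductive auxiliary removal with LiBH4 attacks the exocyclic imide carbonyl selectively and proceeds without enolisation, so C8 is retained and 2 can be recovered.

**Step 4**
Reactants: 7 (2S)-2-[4-(benzyloxy)phenyl]propan-1-ol
Product: 8 (2S)-2-[4-(benzyloxy)phenyl]propanal
Conditions: Dess–Martin periodinane (1.2 equiv), NaHCO3, CH2Cl2, 0 °C; used at once
Reagents that add atoms: none
Why: Dess–Martin oxidation in a buffered, non-basic medium should give the configurationally labile α-aryl aldehyde without enolisation.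

**Step 5**
Reactants: 9 4-bromo-2-methoxyphenol
Product: 10 (4-bromo-2-methoxyphenoxy)(tert-butyl)dimethylsilane
Conditions: TBSCl, imidazole, DMF, rt
Reagents that add atoms: tert-butyldimethylsilyl chloride, CC(C)(C)[Si](C)(C)Cl
Why: Standard imidazole-promoted silylation masks the phenol with a group that tolerates magnesium, hydrogenation, iodine(III), palladium and trifluoroacetic acid and leaves with fluoride at the end.

**Step 6**
Reactants: 10 (4-bromo-2-methoxyphenoxy)(tert-butyl)dimethylsilane; 8 (2S)-2-[4-(benzyloxy)phenyl]propanal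
Product: 12 (1R,2S)-2-[4-(benzyloxy)phenyl]-1-{4-[(tert-butyldimethylsilyl)oxy]-3-methoxyphenyl}propan-1-ol, via arylmagnesium bromide 11 (not isolated)
Conditions: 10 (1.3 equiv), Mg, THF, 40 °C; then 8, THF, −78 °C; aq NH4Cl; chromatographic removal of the C7 epimer
Reagents that add atoms: magnesium, [Mg] (present in 11 only)
Why: In this Grignard addition under Felkin–Anh control the C8 aryl group stands perpendicular to the carbonyl and the nucleophile enters anti to it past H-8, which sets C7 as R, while at −78 °C addition should outrun enolisation of the aldehyde.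

**Step 7**
Reactants: 12 (1R,2S)-2-[4-(benzyloxy)phenyl]-1-{4-[(tert-butyldimethylsilyl)oxy]-3-methoxyphenyl}propan-1-ol
Product: 13 4-[(1R,2S)-1-{4-[(tert-butyldimethylsilyl)oxy]-3-methoxyphenyl}-1-hydroxypropan-2-yl]phenol
Conditions: H2 (1 atm), 10% Pd/C, EtOAc, rt
Reagents that add atoms: none
Why: Hydrogenolysis of an aryl benzyl ether over Pd/C in neutral ethyl acetate is much faster than cleavage of a free secondary benzylic alcohol, which needs acid, and the silyl ether is inert.

**Step 8**
Reactants: 13 4-[(1R,2S)-1-{4-[(tert-butyldimethylsilyl)oxy]-3-methoxyphenyl}-1-hydroxypropan-2-yl]phenol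
Product: 14 4-[(1R,2R)-1-{4-[(tert-butyldimethylsilyl)oxy]-3-methoxyphenyl}-1-hydroxypropan-2-yl]-4-methoxycyclohexa-2,5-dien-1-one
Conditions: PhI(OAc)2 (1.1 equiv), MeOH, 0 °C; NaHCO3 work-up
Reagents that add atoms: methanol, CO
Why: In this iodine(III) oxidative dearomatisation of a para-alkylphenol only the free phenol binds iodine, solvent methanol captures C4 (the C7 hydroxyl could only form an oxetane there), and no stereocentre arises because the two ring halves are identical; the C8 descriptor changes to R by ranking alone.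

**Step 9**
Reactants: 14 4-[(1R,2R)-1-{4-[(tert-butyldimethylsilyl)oxy]-3-methoxyphenyl}-1-hydroxypropan-2-yl]-4-methoxycyclohexa-2,5-dien-1-one
Product: 15 (2R,3R,3aR,7aS)-2-{4-[(tert-butyldimethylsilyl)oxy]-3-methoxyphenyl}-3a-methoxy-3-methyl-3,3a,7,7a-tetrahydro-1-benzofuran-6(2H)-one (cis-fused; aryl, 3-Me, 3a-OMe and H-7a on one face)
Conditions: DBU (0.2 equiv), CH2Cl2, rt, until the isomer ratio no longer changes
Reagents that add atoms: none
Why: DBU activates the C7 hydroxyl as a general base, its oxygen adds to the β-carbon C5 of one enone arm and the C1–C6 enolate is protonated at C6; each event is reversible through E1cB ring opening, so the product ratio should settle at its thermodynamic value. The closest known reaction type is the intramolecular oxa-Michael desymmetrisation of 4-(2-hydroxyethyl)-4-oxy-cyclohexa-2,5-dienones to cis-fused tetrahydrobenzofuran-6-ones. The ring O–C7–C8–C4–C5 closes in the 5-exo-trig mode (C5=C6 lies outside the forming ring), and the short tether reaches C5 only from the ring face that carries C8, so C5 is set by C4 as the cis fusion (H-5 syn to 4-OMe). C4 is set by the choice of arm, which C8 and C7 control: closure on one arm places 8-Me and the 7-aryl group on the convex face beside 4-OMe and H-5, whereas closure on the other presses 8-Me against C3 and the aryl group over C6 in the concave fold. The only selectivity needed is this diastereotopic-group selection (the arms are constitutionally identical, so no regiochemical question exists), and it is secured because the Felkin adduct puts Me and aryl cis on the new ring, so both favour the same arm. A catalytic amidine leaves the aryl silyl ether and the acid-labile benzylic C7–O bond alone, which is why base and not acid catalysis is chosen.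

**Step 10**
Reactants: 15 (2R,3R,3aR,7aS)-2-{4-[(tert-butyldimethylsilyl)oxy]-3-methoxyphenyl}-3a-methoxy-3-methyl-3,3a,7,7a-tetrahydro-1-benzofuran-6(2H)-one
Product: 16 (2R,3R,3aS,7aS)-2-{4-[(tert-butyldimethylsilyl)oxy]-3-methoxyphenyl}-5-iodo-3a-methoxy-3-methyl-3,3a,7,7a-tetrahydro-1-benzofuran-6(2H)-one (same geometry as 15; the 3a descriptor changes by ranking only)
Conditions: I2 (2 equiv), pyridine–CH2Cl2 1:1, 0 °C → rt
Reagents that add atoms: iodine, II
Why: Pyridine-promoted α-iodination of an enone (addition–iodination–elimination, known for 4,4-disubstituted cyclohexenones) can act only on C2=C3, the one enone left, and from here C4 stays stereogenic even if the oxa-Michael reaction reversed.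

**Step 11**
Reactants: 16 (2R,3R,3aS,7aS)-2-{4-[(tert-butyldimethylsilyl)oxy]-3-methoxyphenyl}-5-iodo-3a-methoxy-3-methyl-3,3a,7,7a-tetrahydro-1-benzofuran-6(2H)-one; 17 allyltributylstannane
Product: 18 (2R,3R,3aR,7aS)-5-allyl-2-{4-[(tert-butyldimethylsilyl)oxy]-3-methoxyphenyl}-3a-methoxy-3-methyl-3,3a,7,7a-tetrahydro-1-benzofuran-6(2H)-one
Conditions: 17 (1.5 equiv), Pd2(dba)3 (5 mol %), AsPh3 (20 mol %), CuI (10 mol %), NMP, rt
Reagents that add atoms: allyltributylstannane (17), C=CC[Sn](CCCC)(CCCC)CCCC
Why: Stille coupling of an α-iodoenone with an allylstannane runs at room temperature with a weakly donating arsine ligand and copper(I) co-catalysis, and without fluoride or strong base, so the silyl ether and the β-alkoxy ketone persist.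

**Step 12**
Reactants: 18 (2R,3R,3aR,7aS)-5-allyl-2-{4-[(tert-butyldimethylsilyl)oxy]-3-methoxyphenyl}-3a-methoxy-3-methyl-3,3a,7,7a-tetrahydro-1-benzofuran-6(2H)-one
Product: 19 (4S,5S)-2-allyl-4-[(2R)-1-{4-[(tert-butyldimethylsilyl)oxy]-3-methoxyphenyl}propan-2-yl]-5-hydroxy-4-methoxycyclohex-2-en-1-one (4-OMe and 5-OH trans)
Conditions: Et3SiH (5 equiv), TFA (5 equiv), CH2Cl2, −40 → 0 °C
Reagents that add atoms: none
Why: In this ionic hydrogenation of a 2-aryltetrahydrofuran TFA ionises only the C7–O bond, whose cation is stabilised by the para-silyloxy group, excess silane should quench it to CH2 before H-8 can be lost, O5 departs as a plain alcohol so no C6 enol can trap the cation, and the monosubstituted alkene, enone, C4–OMe and aryl silyl ether are not affected at this temperature.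

**Step 13**
Reactants: 19 (4S,5S)-2-allyl-4-[(2R)-1-{4-[(tert-butyldimethylsilyl)oxy]-3-methoxyphenyl}propan-2-yl]-5-hydroxy-4-methoxycyclohex-2-en-1-one
Product: 20 (4S,5S)-2-allyl-4-[(2R)-1-{4-[(tert-butyldimethylsilyl)oxy]-3-methoxyphenyl}propan-2-yl]-4,5-dimethoxycyclohex-2-en-1-one
Conditions: Me3OBF4 (3 equiv), Proton Sponge (3.5 equiv), 4 Å MS, CH2Cl2, 0 °C → rt
Reagents that add atoms: trimethyloxonium tetrafluoroborate, C[O+](C)C.F[B-](F)(F)F
Why: O-methylation with Meerwein salt and a non-nucleophilic, kinetically slow base is the accepted method for hindered aldol-type alcohols because it avoids retro-aldol cleavage and β-elimination, and it places the methyl group on O5 unambiguously.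

**Step 14**
Reactants: 20 (4S,5S)-2-allyl-4-[(2R)-1-{4-[(tert-butyldimethylsilyl)oxy]-3-methoxyphenyl}propan-2-yl]-4,5-dimethoxycyclohex-2-en-1-one
Product: 22 (4S)-2-allyl-4-[(2R)-1-{4-[(tert-butyldimethylsilyl)oxy]-3-methoxyphenyl}propan-2-yl]-4,5-dimethoxycyclohexa-2,5-dien-1-one, via trimethylsilyl dienol ether 21 (not isolated)
Conditions: TMSCl, LiHMDS, THF, −78 °C (in-situ quench); volatiles off; Pd(OAc)2 (1.1 equiv), MeCN, rt
Reagents that add atoms: chlorotrimethylsilane, C[Si](C)(C)Cl (silyl group present in 21 only)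
Why: In this Saegusa–Ito oxidation deprotonation is possible only at C6 (C2 is sp2, C4 quaternary), silylation at −78 °C should outrun loss of methoxide, and Pd(II) binds C6 on the face away from the side chain and 5-OMe, i.e. syn to the single H-5 needed for β-hydride elimination, as in the known conversion of β-alkoxy ketones into β-alkoxy enones.

**Step 15**
Reactants: 22 (4S)-2-allyl-4-[(2R)-1-{4-[(tert-butyldimethylsilyl)oxy]-3-methoxyphenyl}propan-2-yl]-4,5-dimethoxycyclohexa-2,5-dien-1-one
Product: 23 (4S)-2-allyl-4-[(2R)-1-(4-hydroxy-3-methoxyphenyl)propan-2-yl]-4,5-dimethoxycyclohexa-2,5-dien-1-one (target)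
Conditions: TBAF–AcOH (1:1, 1.2 equiv), THF, 0 °C
Reagents that add atoms: none
Why: Fluoride cleavage of an aryl silyl ether is fast at 0 °C, and the acetic acid buffer keeps phenoxide basicity away from the cross-conjugated dienone and its stereocentres.

**Compound list**
1 | 4-(benzyloxy)phenylacetic acid | O=C(O)Cc1ccc(OCc2ccccc2)cc1 | starting material
2 | (S)-4-benzyl-1,3-oxazolidin-2-one | O=C1N[C@@H](Cc2ccccc2)CO1 | starting material
3 | [4-(benzyloxy)phenyl]acetic pivalic anhydride | CC(C)(C)C(=O)OC(=O)Cc1ccc(OCc2ccccc2)cc1 | intermediate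
4 | (S)-4-benzyl-3-{[4-(benzyloxy)phenyl]acetyl}-1,3-oxazolidin-2-one | O=C(Cc1ccc(OCc2ccccc2)cc1)N1C(=O)OC[C@@H]1Cc1ccccc1 | intermediate
5 | sodium Z-enolate of 4 | [Na+].[O-]/C(=C\c1ccc(OCc2ccccc2)cc1)N1C(=O)OC[C@@H]1Cc1ccccc1 | intermediate
6 | (4S)-4-benzyl-3-{(2S)-2-[4-(benzyloxy)phenyl]propanoyl}-1,3-oxazolidin-2-one | C[C@@H](c1ccc(OCc2ccccc2)cc1)C(=O)N1C(=O)OC[C@@H]1Cc1ccccc1 | intermediate
7 | (2S)-2-[4-(benzyloxy)phenyl]propan-1-ol | C[C@@H](c1ccc(OCc2ccccc2)cc1)CO | intermediate
8 | (2S)-2-[4-(benzyloxy)phenyl]propanal | C[C@@H](c1ccc(OCc2ccccc2)cc1)C=O | intermediate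
9 | 4-bromo-2-methoxyphenol | COc1cc(Br)ccc1O | starting material
10 | (4-bromo-2-methoxyphenoxy)(tert-butyl)dimethylsilane | COc1cc(Br)ccc1O[Si](C)(C)C(C)(C)C | intermediate
11 | {4-[(tert-butyldimethylsilyl)oxy]-3-methoxyphenyl}magnesium bromide | COc1cc([Mg]Br)ccc1O[Si](C)(C)C(C)(C)C | intermediate
12 | (1R,2S)-2-[4-(benzyloxy)phenyl]-1-{4-[(tert-butyldimethylsilyl)oxy]-3-methoxyphenyl}propan-1-ol | C[C@@H](c1ccc(OCc2ccccc2)cc1)[C@@H](O)c1ccc(O[Si](C)(C)C(C)(C)C)c(OC)c1 | intermediate
13 | 4-[(1R,2S)-1-{4-[(tert-butyldimethylsilyl)oxy]-3-methoxyphenyl}-1-hydroxypropan-2-yl]phenol | C[C@@H](c1ccc(O)cc1)[C@@H](O)c1ccc(O[Si](C)(C)C(C)(C)C)c(OC)c1 | intermediate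
14 | 4-[(1R,2R)-1-{4-[(tert-butyldimethylsilyl)oxy]-3-methoxyphenyl}-1-hydroxypropan-2-yl]-4-methoxycyclohexa-2,5-dien-1-one | COC1([C@H](C)[C@@H](O)c2ccc(O[Si](C)(C)C(C)(C)C)c(OC)c2)C=CC(=O)C=C1 | intermediate
15 | (2R,3R,3aR,7aS)-2-{4-[(tert-butyldimethylsilyl)oxy]-3-methoxyphenyl}-3a-methoxy-3-methyl-3,3a,7,7a-tetrahydro-1-benzofuran-6(2H)-one | O=C1C=C[C@@]2(OC)[C@H](C)[C@H](c3ccc(O[Si](C)(C)C(C)(C)C)c(OC)c3)O[C@H]2C1 | intermediate
16 | (2R,3R,3aS,7aS)-2-{4-[(tert-butyldimethylsilyl)oxy]-3-methoxyphenyl}-5-iodo-3a-methoxy-3-methyl-3,3a,7,7a-tetrahydro-1-benzofuran-6(2H)-one | O=C1C(I)=C[C@@]2(OC)[C@H](C)[C@H](c3ccc(O[Si](C)(C)C(C)(C)C)c(OC)c3)O[C@H]2C1 | intermediate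
17 | allyltributylstannane | C=CC[Sn](CCCC)(CCCC)CCCC | starting material
18 | (2R,3R,3aR,7aS)-5-allyl-2-{4-[(tert-butyldimethylsilyl)oxy]-3-methoxyphenyl}-3a-methoxy-3-methyl-3,3a,7,7a-tetrahydro-1-benzofuran-6(2H)-one | C=CCC1=C[C@@]2(OC)[C@H](C)[C@H](c3ccc(O[Si](C)(C)C(C)(C)C)c(OC)c3)O[C@H]2CC1=O | intermediate
19 | (4S,5S)-2-allyl-4-[(2R)-1-{4-[(tert-butyldimethylsilyl)oxy]-3-methoxyphenyl}propan-2-yl]-5-hydroxy-4-methoxycyclohex-2-en-1-one | C=CCC1=C[C@@](OC)([C@H](C)Cc2ccc(O[Si](C)(C)C(C)(C)C)c(OC)c2)[C@@H](O)CC1=O | intermediate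
20 | (4S,5S)-2-allyl-4-[(2R)-1-{4-[(tert-butyldimethylsilyl)oxy]-3-methoxyphenyl}propan-2-yl]-4,5-dimethoxycyclohex-2-en-1-one | C=CCC1=C[C@@](OC)([C@H](C)Cc2ccc(O[Si](C)(C)C(C)(C)C)c(OC)c2)[C@@H](OC)CC1=O | intermediate
21 | trimethylsilyl dienol ether of 20 (C1–OSiMe3, C1=C6, C2=C3; C4, C5 and C8 as in 20) | C=CCC1=C[C@@](OC)([C@H](C)Cc2ccc(O[Si](C)(C)C(C)(C)C)c(OC)c2)[C@@H](OC)C=C1O[Si](C)(C)C | intermediate
22 | (4S)-2-allyl-4-[(2R)-1-{4-[(tert-butyldimethylsilyl)oxy]-3-methoxyphenyl}propan-2-yl]-4,5-dimethoxycyclohexa-2,5-dien-1-one | C=CCC1=C[C@@](OC)([C@H](C)Cc2ccc(O[Si](C)(C)C(C)(C)C)c(OC)c2)C(OC)=CC1=O | intermediate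
23 | (4S)-2-allyl-4-[(2R)-1-(4-hydroxy-3-methoxyphenyl)propan-2-yl]-4,5-dimethoxycyclohexa-2,5-dien-1-one | C=CCC1=C[C@@](OC)([C@H](C)Cc2ccc(O)c(OC)c2)C(OC)=CC1=O | target

Total step count: 15. Longest linear sequence: 14 (steps 1–4 and 6–15; step 5 is the side branch).

**Steps most likely to fail**

Step 9. The two enone arms may be discriminated too weakly, either because the energy gap between the two cis-fused bicycles is smaller than the convex/concave argument suggests or because equilibration under the amidine is too slow. The fallback sets out from 14 and returns at 15. It replaces thermodynamic substrate control by kinetic catalyst control: a chiral BINOL-derived phosphoric acid, a catalyst class established for enantioselective oxa-Michael desymmetrisation of such dienones, is used in the enantiomeric form that reinforces the substrate bias. Any wrong diastereomer is separated and returned to the 14/15 manifold with DBU. This detour makes no new compound (F0).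

Step 12. Three processes may interfere. Proton loss from the C7 cation would scramble C8 on re-protonation, the acid may dehydrate the liberated aldol unit, and the plain ether may ionise too slowly at low temperature. The fallback sets out from 18 and returns at 22, bypassing steps 13 and 14 as well.
- Compound 18 is converted with LiHMDS/TMSCl into the trimethylsilyl dienol ether of the bicycle F1.
- Pd(OAc)2 in acetonitrile turns this into the 3,3a-dihydrobenzofuran-6(2H)-one F2, in which O5 belongs to a vinylogous ester and is a far better leaving group.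
- Et3SiH/TFA should then act already at −78 °C and give the 5-hydroxy-dienone (vinylogous acid) F3.
- F3 is O-methylated under equilibrating conditions (HC(OMe)3, MeOH, cat. CSA), and 22 is separated from the C1-methylated isomer.

This detour is kept in reserve for two reasons. The released enol carbon C6 can compete with the silane for the cation, and the methylation is not regiospecific.

Step 14. Methanol may be lost from the C6 enolate or its silyl ether by E1cB, or palladium hydride may move the allyl double bond into conjugation. The fallback sets out from 19 and returns at 22. It changes the oxidation level instead of dehydrogenating. Dess–Martin oxidation of the C5 alcohol gives the cyclohex-4-ene-1,3-dione F4 (the keto tautomer of F3). Enol etherification with HC(OMe)3/MeOH/cat. CSA then gives 22 after chromatographic separation. No enolate carrying a β-leaving group and no palladium are involved.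

**Further compounds**
F0 | step 9 | none | none
F1 | step 12 | trimethylsilyl dienol ether of 18 (C1–OSiMe3, C1=C6; ring fusion as in 18) | C=CCC1=C[C@@]2(OC)[C@H](C)[C@H](c3ccc(O[Si](C)(C)C(C)(C)C)c(OC)c3)O[C@H]2C=C1O[Si](C)(C)C
F2 | step 12 | (2R,3R,3aR)-5-allyl-2-{4-[(tert-butyldimethylsilyl)oxy]-3-methoxyphenyl}-3a-methoxy-3-methyl-3,3a-dihydro-1-benzofuran-6(2H)-one | C=CCC1=C[C@@]2(OC)[C@H](C)[C@H](c3ccc(O[Si](C)(C)C(C)(C)C)c(OC)c3)OC2=CC1=O
F3 | step 12 | (4S)-2-allyl-4-[(2R)-1-{4-[(tert-butyldimethylsilyl)oxy]-3-methoxyphenyl}propan-2-yl]-5-hydroxy-4-methoxycyclohexa-2,5-dien-1-one | C=CCC1=C[C@@](OC)([C@H](C)Cc2ccc(O[Si](C)(C)C(C)(C)C)c(OC)c2)C(O)=CC1=O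
F4 | step 14 | (6S)-4-allyl-6-[(2R)-1-{4-[(tert-butyldimethylsilyl)oxy]-3-methoxyphenyl}propan-2-yl]-6-methoxycyclohex-4-ene-1,3-dione | C=CCC1=C[C@@](OC)([C@H](C)Cc2ccc(O[Si](C)(C)C(C)(C)C)c(OC)c2)C(=O)CC1=O
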